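Ring A of colpol is a 4-methoxyphenol. Its C-OH and C-OMe carbons are para, the butenyl CH2 sits on the carbon beside C-OH, and bromine sits on the carbon beside C-OMe. A Dötz benzannulation produces exactly this 1,2,4,5-pattern, so ring A is cut into an α-silylvinyl(methoxy)carbene of Cr(CO)5, one CO ligand and a terminal alkyne. A single heating step makes three C-C bonds and the whole ring at the end of a skipped diyne that already carries ring B as its bromoresorcinol dipivalate. Silicon marks the future C-Br carbon, and the untouched internal alkyne becomes the Z-alkene.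

Key step: step 8

Remark: SMILES cannot show an η6 bond, so in 16 the arene and the Cr(CO)3 unit are written side by side; the chromium sits on the newly formed ring A.

Step 1
Reactants: 1 4-bromo-3,5-dihydroxybenzoic acid
Product: 3 4-bromo-3,5-bis(2,2-dimethylpropanoyloxy)benzoic acid, via mixed pivalic anhydride 2 (not isolated)
Conditions: PivCl (3.5 equiv), pyridine, DMAP (cat.), CH2Cl2, 0 °C to rt; then THF/H2O, rt; 1 M HCl work-up
Reagents that add atoms: pivaloyl chloride CC(C)(C)C(=O)Cl; water O
Why: Pyridine/DMAP-promoted O-acylation caps both phenols as hindered, electron-withdrawing esters that later survive carbonate and deactivate ring B towards NBS, while the carboxyl group is acylated only transiently to anhydride 2, which water cleaves at its less hindered aroyl carbonyl.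

Step 2
Reactants: 3 4-bromo-3,5-bis(2,2-dimethylpropanoyloxy)benzoic acid
Product: 4 2-bromo-5-(hydroxymethyl)-1,3-phenylene bis(2,2-dimethylpropanoate)
Conditions: BH3·THF (2 equiv), THF, 0 °C to rt; then aq. NH4Cl
Reagents that add atoms: none
Why: Chemoselective borane reduction, in which the acid is activated as an acyloxyborane and reduced far faster than the two aryl pivalates, while the aryl bromide is inert to BH3.

Step 3
Reactants: 4 2-bromo-5-(hydroxymethyl)-1,3-phenylene bis(2,2-dimethylpropanoate)
Product: 5 2-bromo-5-(bromomethyl)-1,3-phenylene bis(2,2-dimethylpropanoate)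
Conditions: CBr4, PPh3, CH2Cl2, 0 °C
Reagents that add atoms: tetrabromomethane BrC(Br)(Br)Br
Why: Appel reaction, in which the alkoxyphosphonium ion of the primary benzylic alcohol is displaced by bromide under neutral conditions that leave the esters alone.

Step 4
Reactants: 6 3-bromo-1-(trimethylsilyl)prop-1-yne; 7 ethynylmagnesium bromide (1.4 equiv)
Product: 8 1-(trimethylsilyl)penta-1,4-diyne
Conditions: CuCl (5 mol %), THF, 0 °C to 50 °C; aq. NH4Cl; distillation
Reagents that add atoms: none
Why: Copper-catalysed SN2 alkynylation of a propargylic bromide by an ethynyl Grignard reagent, a standard entry to skipped diynes, in which the silyl cap hinders attack at the far alkyne terminus (allene pathway) and the excess of 7 suppresses a second alkylation.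

Step 5
Reactants: 5 2-bromo-5-(bromomethyl)-1,3-phenylene bis(2,2-dimethylpropanoate); 8 1-(trimethylsilyl)penta-1,4-diyne
Product: 9 2-bromo-5-[6-(trimethylsilyl)hexa-2,5-diyn-1-yl]-1,3-phenylene bis(2,2-dimethylpropanoate)
Conditions: CuI (1.0 equiv), NaI (1.0 equiv), K2CO3 (1.5 equiv), DMF, rt, Ar
Reagents that add atoms: none
Why: Copper-mediated sp-sp3 coupling of a terminal alkyne with a benzylic halide under carbonate/iodide conditions, the routine method for skipped polyynes, in which K2CO3 at room temperature is too weak to cleave aryl pivalates or the alkynyl C-Si bond, and no palladium is present that could touch the aryl bromide.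

Step 6
Reactants: 9 2-bromo-5-[6-(trimethylsilyl)hexa-2,5-diyn-1-yl]-1,3-phenylene bis(2,2-dimethylpropanoate)
Product: 10 2-bromo-5-(hexa-2,5-diyn-1-yl)-1,3-phenylene bis(2,2-dimethylpropanoate)
Conditions: AgNO3 (10 mol %), CH2Cl2/MeOH/H2O, rt, dark
Reagents that add atoms: none
Why: Silver-catalysed protiodesilylation of a 1-(trimethylsilyl)alkyne runs at neutral pH, so it spares the aryl pivalates and the base-sensitive bis-propargylic CH2 that K2CO3/MeOH or unbuffered fluoride would endanger.

Step 7
Reactants: 11 (1-bromoethenyl)trimethylsilane; 12 hexacarbonylchromium Cr(CO)6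
Product: 15 pentacarbonyl[methoxy(1-(trimethylsilyl)ethenyl)carbene]chromium, via 1-(trimethylsilyl)ethenyllithium 13 (not isolated), via lithium acylchromate 14 (not isolated)
Conditions: t-BuLi (2.0 equiv), Et2O, −78 °C; Cr(CO)6, −78 °C to rt; evaporate; MeOTf, CH2Cl2, 0 °C to rt
Reagents that add atoms: methyl trifluoromethanesulfonate COS(=O)(=O)C(F)(F)F
Why: Classical Fischer carbene synthesis, in which bromine-lithium exchange gives 13, addition to a CO ligand of Cr(CO)6 gives acylate 14 and hard O-methylation gives 15, with the α-silyl group shielding the vinyl unit from the polymerisation that plagues the unsubstituted vinyl complex.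

Step 8
Reactants: 10 2-bromo-5-(hexa-2,5-diyn-1-yl)-1,3-phenylene bis(2,2-dimethylpropanoate); 15 pentacarbonyl[methoxy(1-(trimethylsilyl)ethenyl)carbene]chromium
Product: 17 2-bromo-5-{4-[2-hydroxy-5-methoxy-4-(trimethylsilyl)phenyl]but-2-yn-1-yl}-1,3-phenylene bis(2,2-dimethylpropanoate), via tricarbonylchromium arene complex 16 (not isolated)
Conditions: 10 (1.0 equiv), 15 (1.1 equiv), THF (0.1 M, degassed), 50 °C, Ar; then Et2O, air, daylight, rt
Reagents that add atoms: none
Why: Thermal loss of a cis CO from 15 frees a site on zerovalent chromium for the terminal triple bond of 10; insertion gives an η3-vinylcarbene, CO migration gives an η4-dienylketene, and six-electron ring closure followed by enolisation delivers the phenol as its Cr(CO)3 complex 16, from which air removes the metal to give 17. This is the Dötz benzannulation of an α-substituted alkenyl(methoxy)carbene complex with a 1-alkyne, the variant that gives phenols most dependably because no existing arene has to be dearomatised. Ring A is closed as a formal [3+2+1] assembly (three carbons of the carbene ligand, two alkyne carbons, one CO), the last bond coming from the 6π electrocyclisation of the dienylketene that joins the ketene carbon to the former vinyl CH2. No stereocentre is created. Two selectivities are needed: alkyne orientation, secured because the bulkier CH2-bearing end takes the new carbene position away from the close CO contact of the inner position and so ends beside the CO-derived C-OH while the alkyne CH bonds to C-OMe; and choice between the two triple bonds of 10, secured by the smaller steric demand of the monosubstituted alkyne at the crowded Cr(CO)4 fragment, by near-equimolar 15, and by the one-carbon spacer, which is too short for the vinylcarbene to reach the second alkyne. The SiMe3 group is only a spectator here and ends on the ring carbon ortho to OMe, where bromine is required.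

Step 9
Reactants: 17 2-bromo-5-{4-[2-hydroxy-5-methoxy-4-(trimethylsilyl)phenyl]but-2-yn-1-yl}-1,3-phenylene bis(2,2-dimethylpropanoate)
Product: 18 2-bromo-5-{4-[2-(2,2-dimethylpropanoyloxy)-5-methoxy-4-(trimethylsilyl)phenyl]but-2-yn-1-yl}-1,3-phenylene bis(2,2-dimethylpropanoate)
Conditions: PivCl, Et3N, DMAP (cat.), CH2Cl2, 0 °C to rt
Reagents that add atoms: pivaloyl chloride CC(C)(C)C(=O)Cl
Why: DMAP-catalysed O-acylation carried out at once, which turns the strongest director of ring A into a weak one so that OMe governs the next step, prevents NBS oxidation to the quinone and stops cycloisomerisation of the o-(alk-2-ynyl)phenol to a benzofuran.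

Step 10
Reactants: 18 2-bromo-5-{4-[2-(2,2-dimethylpropanoyloxy)-5-methoxy-4-(trimethylsilyl)phenyl]but-2-yn-1-yl}-1,3-phenylene bis(2,2-dimethylpropanoate)
Product: 19 2-bromo-5-{4-[4-bromo-2-(2,2-dimethylpropanoyloxy)-5-methoxyphenyl]but-2-yn-1-yl}-1,3-phenylene bis(2,2-dimethylpropanoate)
Conditions: NBS (1.05 equiv), MeCN, 0 °C to rt, dark; aq. Na2S2O3 work-up
Reagents that add atoms: N-bromosuccinimide O=C1CCC(=O)N1Br
Why: Electrophilic ipso-bromodesilylation, in which attack at the silylated carbon (ortho to OMe, para to the CH2 group) is favoured by β-silicon stabilisation of the Wheland ion, whereas ring B with bromine and two acyloxy groups is deactivated and an unactivated dialkyl alkyne is inert to NBS in the dark.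

Step 11
Reactants: 19 2-bromo-5-{4-[4-bromo-2-(2,2-dimethylpropanoyloxy)-5-methoxyphenyl]but-2-yn-1-yl}-1,3-phenylene bis(2,2-dimethylpropanoate)
Product: 20 2-bromo-5-{(2Z)-4-[4-bromo-2-(2,2-dimethylpropanoyloxy)-5-methoxyphenyl]but-2-en-1-yl}-1,3-phenylene bis(2,2-dimethylpropanoate)
Conditions: H2 (1 atm), Pd/CaCO3 poisoned with Pb(OAc)2, quinoline, EtOAc, rt, stopped after one equivalent of H2
Reagents that add atoms: none
Why: Lindlar-type semi-hydrogenation, in which syn delivery of one H2 to the alkyne adsorbed on lead- and quinoline-poisoned palladium sets the Z geometry, and at 1 atm and room temperature aryl bromides and esters are not reduced.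

Step 12
Reactants: 20 2-bromo-5-{(2Z)-4-[4-bromo-2-(2,2-dimethylpropanoyloxy)-5-methoxyphenyl]but-2-en-1-yl}-1,3-phenylene bis(2,2-dimethylpropanoate)
Product: 21 colpol, 2-bromo-5-[(2Z)-4-(4-bromo-2-hydroxy-5-methoxyphenyl)but-2-en-1-yl]benzene-1,3-diol
Conditions: NaOMe (4 equiv), MeOH (degassed), 0 °C to rt, Ar; then 1 M HCl to pH 4
Reagents that add atoms: none
Why: Methoxide transesterification expels the three phenoxides as good leaving groups, while the methyl ether, both aryl bromides and the isolated Z-alkene (whose allylic C-H bonds are far too weakly acidic for methoxide) stay untouched and exclusion of air protects the electron-rich phenoxides.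

Compound list
1 | 4-bromo-3,5-dihydroxybenzoic acid | OC(=O)c1cc(O)c(Br)c(O)c1 | starting material
2 | 4-bromo-3,5-bis(2,2-dimethylpropanoyloxy)benzoic 2,2-dimethylpropanoic anhydride | CC(C)(C)C(=O)OC(=O)c1cc(OC(=O)C(C)(C)C)c(Br)c(OC(=O)C(C)(C)C)c1 | intermediate
3 | 4-bromo-3,5-bis(2,2-dimethylpropanoyloxy)benzoic acid | OC(=O)c1cc(OC(=O)C(C)(C)C)c(Br)c(OC(=O)C(C)(C)C)c1 | intermediate
4 | 2-bromo-5-(hydroxymethyl)-1,3-phenylene bis(2,2-dimethylpropanoate) | OCc1cc(OC(=O)C(C)(C)C)c(Br)c(OC(=O)C(C)(C)C)c1 | intermediate
5 | 2-bromo-5-(bromomethyl)-1,3-phenylene bis(2,2-dimethylpropanoate) | BrCc1cc(OC(=O)C(C)(C)C)c(Br)c(OC(=O)C(C)(C)C)c1 | intermediate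
6 | 3-bromo-1-(trimethylsilyl)prop-1-yne | BrCC#C[Si](C)(C)C | starting material
7 | ethynylmagnesium bromide | C#C[Mg]Br | starting material
8 | 1-(trimethylsilyl)penta-1,4-diyne | C#CCC#C[Si](C)(C)C | intermediate
9 | 2-bromo-5-[6-(trimethylsilyl)hexa-2,5-diyn-1-yl]-1,3-phenylene bis(2,2-dimethylpropanoate) | C[Si](C)(C)C#CCC#CCc1cc(OC(=O)C(C)(C)C)c(Br)c(OC(=O)C(C)(C)C)c1 | intermediate
10 | 2-bromo-5-(hexa-2,5-diyn-1-yl)-1,3-phenylene bis(2,2-dimethylpropanoate) | C#CCC#CCc1cc(OC(=O)C(C)(C)C)c(Br)c(OC(=O)C(C)(C)C)c1 | intermediate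
11 | (1-bromoethenyl)trimethylsilane | C=C(Br)[Si](C)(C)C | starting material
12 | hexacarbonylchromium Cr(CO)6 | O=C=[Cr](=C=O)(=C=O)(=C=O)(=C=O)=C=O | starting material
13 | 1-(trimethylsilyl)ethenyllithium | [Li]C(=C)[Si](C)(C)C | intermediate
14 | lithium pentacarbonyl[1-oxido-2-(trimethylsilyl)prop-2-en-1-ylidene]chromate | [Li+].[O-]C(C(=C)[Si](C)(C)C)=[Cr](=C=O)(=C=O)(=C=O)(=C=O)=C=O | intermediate
15 | pentacarbonyl[methoxy(1-(trimethylsilyl)ethenyl)carbene]chromium | COC(C(=C)[Si](C)(C)C)=[Cr](=C=O)(=C=O)(=C=O)(=C=O)=C=O | intermediate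
16 | tricarbonyl(η6-arene)chromium complex of 17, chromium on ring A | COc1cc(CC#CCc2cc(OC(=O)C(C)(C)C)c(Br)c(OC(=O)C(C)(C)C)c2)c(O)cc1[Si](C)(C)C.O=C=[Cr](=C=O)=C=O | intermediate
17 | 2-bromo-5-{4-[2-hydroxy-5-methoxy-4-(trimethylsilyl)phenyl]but-2-yn-1-yl}-1,3-phenylene bis(2,2-dimethylpropanoate) | COc1cc(CC#CCc2cc(OC(=O)C(C)(C)C)c(Br)c(OC(=O)C(C)(C)C)c2)c(O)cc1[Si](C)(C)C | intermediate
18 | 2-bromo-5-{4-[2-(2,2-dimethylpropanoyloxy)-5-methoxy-4-(trimethylsilyl)phenyl]but-2-yn-1-yl}-1,3-phenylene bis(2,2-dimethylpropanoate) | COc1cc(CC#CCc2cc(OC(=O)C(C)(C)C)c(Br)c(OC(=O)C(C)(C)C)c2)c(OC(=O)C(C)(C)C)cc1[Si](C)(C)C | intermediate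
19 | 2-bromo-5-{4-[4-bromo-2-(2,2-dimethylpropanoyloxy)-5-methoxyphenyl]but-2-yn-1-yl}-1,3-phenylene bis(2,2-dimethylpropanoate) | COc1cc(CC#CCc2cc(OC(=O)C(C)(C)C)c(Br)c(OC(=O)C(C)(C)C)c2)c(OC(=O)C(C)(C)C)cc1Br | intermediate
20 | 2-bromo-5-{(2Z)-4-[4-bromo-2-(2,2-dimethylpropanoyloxy)-5-methoxyphenyl]but-2-en-1-yl}-1,3-phenylene bis(2,2-dimethylpropanoate) | COc1cc(C/C=C\Cc2cc(OC(=O)C(C)(C)C)c(Br)c(OC(=O)C(C)(C)C)c2)c(OC(=O)C(C)(C)C)cc1Br | intermediate
21 | colpol, 2-bromo-5-[(2Z)-4-(4-bromo-2-hydroxy-5-methoxyphenyl)but-2-en-1-yl]benzene-1,3-diol | COc1cc(C/C=C\Cc2cc(O)c(Br)c(O)c2)c(O)cc1Br | target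

Total step count: 12.
Longest linear sequence: 10 steps (1, 2, 3, 5, 6, 8, 9, 10, 11, 12). Steps 4 and 7 are side branches.

Steps most likely to fail

Step 8.
- **What may go wrong:** Insertion at the internal triple bond may compete with insertion at the terminal one. The 1-alkyne may oligomerise on chromium, or the skipped diyne may slowly rearrange during prolonged heating.
- **Fallback:** Ring A is bought as a cresol and functionalised by classical arene chemistry, and the two benzylic halves are then joined through a three-carbon alkyne. This fallback sets out from 5 and comes back at 19.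
- **Ring B half:** Bromide 5 is coupled with commercial ethynyltrimethylsilane under the copper conditions of step 5. This should give 2-bromo-5-[3-(trimethylsilyl)prop-2-yn-1-yl]-1,3-phenylene bis(2,2-dimethylpropanoate) F1. Silver-catalysed desilylation as in step 6 should then give 2-bromo-5-(prop-2-yn-1-yl)-1,3-phenylene bis(2,2-dimethylpropanoate) F2.
- **Ring A half:** Commercial 4-methoxy-2-methylphenol is acylated (PivCl, Et3N, DMAP) to 4-methoxy-2-methylphenyl 2,2-dimethylpropanoate F3. Ring bromination with NBS in MeCN at the open carbon ortho to OMe and para to methyl should give 5-bromo-4-methoxy-2-methylphenyl 2,2-dimethylpropanoate F4. Wohl-Ziegler bromination of the methyl group (NBS, AIBN, PhCF3, reflux) should give 5-bromo-2-(bromomethyl)-4-methoxyphenyl 2,2-dimethylpropanoate F5.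
- **Union:** Copper-mediated coupling of F2 with F5 (CuI, NaI, K2CO3, DMF, rt) gives 19.

Step 5.
- **What may go wrong:** Substitution at the benzylic carbon may be slow. The carbonate would then have time to shift the skipped diyne partner towards an allene or to strip the alkynyl silane.
- **Fallback:** The diyne is built one alkyne at a time. No skipped diyne then has to wait through the slow benzylic coupling, and the second C-C bond is made at a more reactive propargylic bromide. This fallback sets out from 5 and comes back at 9.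
- **Sequence:** Bromide 5 is coupled with prop-2-yn-1-ol (CuI, NaI, K2CO3, DMF, rt) to give 2-bromo-5-(4-hydroxybut-2-yn-1-yl)-1,3-phenylene bis(2,2-dimethylpropanoate) F6. An Appel reaction (CBr4, PPh3, CH2Cl2, 0 °C) gives 2-bromo-5-(4-bromobut-2-yn-1-yl)-1,3-phenylene bis(2,2-dimethylpropanoate) F7. Coupling of F7 with ethynyltrimethylsilane under the same copper conditions gives 9.

Step 10.
- **What may go wrong:** Adventitious HBr may cause protodesilylation alongside ipso attack, so that the exchange degrades into mixtures of silylated, protonated and brominated material.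
- **Fallback:** Silicon is removed on purpose, and the bromine is then placed by ordinary C-H substitution. This fallback sets out from 18 and comes back at 19.
- **Sequence:** Treatment of 18 with CF3CO2H in CH2Cl2 (0 °C to rt) should protodesilylate the electron-rich arylsilane to 2-bromo-5-{4-[2-(2,2-dimethylpropanoyloxy)-5-methoxyphenyl]but-2-yn-1-yl}-1,3-phenylene bis(2,2-dimethylpropanoate) F8. NBS in MeCN in the dark should then brominate ortho to OMe. Of the two ortho carbons, one is wedged between OMe and the CH2 chain. The other is open and para to the chain, and it is the carbon that carries bromine in 19.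

Further compounds
F1 | step 8 | 2-bromo-5-[3-(trimethylsilyl)prop-2-yn-1-yl]-1,3-phenylene bis(2,2-dimethylpropanoate) | C[Si](C)(C)C#CCc1cc(OC(=O)C(C)(C)C)c(Br)c(OC(=O)C(C)(C)C)c1
F2 | step 8 | 2-bromo-5-(prop-2-yn-1-yl)-1,3-phenylene bis(2,2-dimethylpropanoate) | C#CCc1cc(OC(=O)C(C)(C)C)c(Br)c(OC(=O)C(C)(C)C)c1
F3 | step 8 | 4-methoxy-2-methylphenyl 2,2-dimethylpropanoate | COc1ccc(OC(=O)C(C)(C)C)c(C)c1
F4 | step 8 | 5-bromo-4-methoxy-2-methylphenyl 2,2-dimethylpropanoate | COc1cc(C)c(OC(=O)C(C)(C)C)cc1Br
F5 | step 8 | 5-bromo-2-(bromomethyl)-4-methoxyphenyl 2,2-dimethylpropanoate | COc1cc(CBr)c(OC(=O)C(C)(C)C)cc1Br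
F6 | step 5 | 2-bromo-5-(4-hydroxybut-2-yn-1-yl)-1,3-phenylene bis(2,2-dimethylpropanoate) | OCC#CCc1cc(OC(=O)C(C)(C)C)c(Br)c(OC(=O)C(C)(C)C)c1
F7 | step 5 | 2-bromo-5-(4-bromobut-2-yn-1-yl)-1,3-phenylene bis(2,2-dimethylpropanoate) | BrCC#CCc1cc(OC(=O)C(C)(C)C)c(Br)c(OC(=O)C(C)(C)C)c1
F8 | step 10 | 2-bromo-5-{4-[2-(2,2-dimethylpropanoyloxy)-5-methoxyphenyl]but-2-yn-1-yl}-1,3-phenylene bis(2,2-dimethylpropanoate) | COc1ccc(OC(=O)C(C)(C)C)c(CC#CCc2cc(OC(=O)C(C)(C)C)c(Br)c(OC(=O)C(C)(C)C)c2)c1
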